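**Retrosynthetic overview**

1. Feature: in the pyranone ring (O1–C2–C3–C4–C4a–C8a) the ketone carbon C4 is bonded to the C3 methylene, and the next atom C2 carries one H, the phenyl ring and O1. Cutting C3–C4 and C2–H gives the formyl C–H of a salicylaldehyde and the C=CH2 of its O-(1-phenylvinyl) ether 15, an achiral isomer of the target, to be closed by enantioselective Rh-catalysed hydroacylation.
2. The enol ether O–C(Ph)=CH2 comes from an aryl benzoate by titanium methylenation, with the formyl group held as CH2OTBS.
3. The C8 prenyl group comes from an aromatic Claisen shift of the 4-O-(1,1-dimethylallyl) ether of 2,4-dihydroxybenzaldehyde to the carbon between the two oxygens. Both tertiary allyl ethers are made by Pd(0) etherification with carbonate 3, the second one before ring closure so that no base meets the flavanone.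
4. Ring order: the resorcinol ring is bought, the phenyl ring comes with benzoyl chloride, and the pyranone ring is closed last.

Key step: step 11

Assumption: the sense of induction of a given bisphosphine antipode on this oxygen-tethered substrate cannot be predicted with confidence; DTBM-SEGPHOS is to be used as the enantiomer that delivers the (2S)-flavanone, as judged from the first run.

**Route**

Step 1
Reactants: 1 2-methylbut-3-en-2-ol
Product: 3 tert-butyl 2-methylbut-3-en-2-yl carbonate, via lithium 2-methylbut-3-en-2-olate 2 (not isolated)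
Conditions: n-BuLi, THF, 0 °C; then Boc2O, 0 °C to rt; aqueous work-up
Reagents that add atoms: di-tert-butyl dicarbonate, CC(C)(C)OC(=O)OC(=O)OC(C)(C)C; n-butyllithium, [Li]CCCC (its lithium stays in 2 only)
Why: O-acylation of the lithium alkoxide of a tertiary alcohol with Boc2O is standard mixed-carbonate formation and involves no stereocentre.

Step 2
Reactants: 4 2,4-dihydroxybenzaldehyde; 3 tert-butyl 2-methylbut-3-en-2-yl carbonate
Product: 5 2-hydroxy-4-(2-methylbut-3-en-2-yloxy)benzaldehyde
Conditions: Pd(PPh3)4 (cat.), 3 (1.05 equiv), THF, 4 Å MS, 0 °C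
Reagents that add atoms: none
Why: Tsuji–Trost allylic etherification, in which Pd(0) ionises the tertiary carbonate with loss of CO2 and the phenoxide attacks the 1,1-dimethylallyl palladium complex at its substituted terminus under kinetic control at 0 °C, the non-chelated and more acidic 4-OH reacting ahead of the 2-OH that is hydrogen-bonded to the formyl group.

Step 3
Reactants: 5 2-hydroxy-4-(2-methylbut-3-en-2-yloxy)benzaldehyde
Product: 7 2,4-dihydroxy-3-(3-methylbut-2-en-1-yl)benzaldehyde, via Claisen dienone 6 (not isolated)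
Conditions: PhNEt2, 140 °C, argon
Reagents that add atoms: none
Why: Aromatic Claisen rearrangement ([3,3]) of the 1,1-dimethylallyl ether delivers the 3-methylbut-2-enyl group with allylic inversion to an ortho carbon, the chelated 2-OH/CHO pair fixing the ring bonds so that C3 between the two oxygens should be preferred over C5, and the dienone then tautomerises to the phenol.

Step 4
Reactants: 7 2,4-dihydroxy-3-(3-methylbut-2-en-1-yl)benzaldehyde; 3 tert-butyl 2-methylbut-3-en-2-yl carbonate
Product: 8 2-hydroxy-4-(2-methylbut-3-en-2-yloxy)-3-(3-methylbut-2-en-1-yl)benzaldehyde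
Conditions: Pd(PPh3)4 (cat.), 3 (1.1 equiv), THF, 4 Å MS, 0 °C
Reagents that add atoms: none
Why: The same Tsuji–Trost etherification, in which the 4-OH is again the only phenol not held in the hydrogen bond to the formyl group and the low temperature should keep the tertiary ether from re-ionising to the linear prenyl ether.

Step 5
Reactants: 8 2-hydroxy-4-(2-methylbut-3-en-2-yloxy)-3-(3-methylbut-2-en-1-yl)benzaldehyde
Product: 9 6-(hydroxymethyl)-3-(2-methylbut-3-en-2-yloxy)-2-(3-methylbut-2-en-1-yl)phenol
Conditions: NaBH4, THF–MeOH, 0 °C; pH 7 buffer work-up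
Reagents that add atoms: none
Why: Borohydride reduction of the aryl aldehyde leaves the alkenes and the allyl aryl ether untouched, and the neutral work-up avoids ionisation of the electron-rich o-hydroxybenzyl alcohol.

Step 6
Reactants: 9 6-(hydroxymethyl)-3-(2-methylbut-3-en-2-yloxy)-2-(3-methylbut-2-en-1-yl)phenol
Product: 10 6-[(tert-butyldimethylsilyloxy)methyl]-3-(2-methylbut-3-en-2-yloxy)-2-(3-methylbut-2-en-1-yl)phenol
Conditions: TBSCl (1.05 equiv), imidazole, CH2Cl2, 0 °C
Reagents that add atoms: tert-butyldimethylsilyl chloride, CC(C)(C)[Si](C)(C)Cl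
Why: Silylation of the primary benzylic alcohol is faster than that of the phenol, which is shielded by two ortho substituents, so one equivalent of TBSCl should give the mono-ether.

Step 7
Reactants: 10 6-[(tert-butyldimethylsilyloxy)methyl]-3-(2-methylbut-3-en-2-yloxy)-2-(3-methylbut-2-en-1-yl)phenol; 11 benzoyl chloride
Product: 12 6-[(tert-butyldimethylsilyloxy)methyl]-3-(2-methylbut-3-en-2-yloxy)-2-(3-methylbut-2-en-1-yl)phenyl benzoate
Conditions: BzCl, Et3N, DMAP (cat.), CH2Cl2, 0 °C to rt
Reagents that add atoms: none
Why: DMAP-catalysed O-acylation of a hindered phenol by an acid chloride is routine and touches neither the silyl ether nor the allyl groups.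

Step 8
Reactants: 12 6-[(tert-butyldimethylsilyloxy)methyl]-3-(2-methylbut-3-en-2-yloxy)-2-(3-methylbut-2-en-1-yl)phenyl benzoate
Product: 13 tert-butyldimethyl{[4-(2-methylbut-3-en-2-yloxy)-3-(3-methylbut-2-en-1-yl)-2-(1-phenylvinyloxy)benzyl]oxy}silane
Conditions: Cp2TiMe2 (3 equiv), toluene–THF, 65 °C, dark; filtration through Et3N-deactivated silica
Reagents that add atoms: dimethyltitanocene (Petasis reagent), C[Ti](C)(C1C=CC=C1)C1C=CC=C1
Why: Petasis methylenation, in which thermally generated Cp2Ti=CH2 adds [2+2] to the ester carbonyl and cycloreverts to the aryl 1-phenylvinyl ether, is established for aryl benzoates, tolerates alkenes and silyl ethers, and 65 °C should stay below the Claisen threshold of the tertiary allyl ether.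

Step 9
Reactants: 13 tert-butyldimethyl{[4-(2-methylbut-3-en-2-yloxy)-3-(3-methylbut-2-en-1-yl)-2-(1-phenylvinyloxy)benzyl]oxy}silane
Product: 14 [4-(2-methylbut-3-en-2-yloxy)-3-(3-methylbut-2-en-1-yl)-2-(1-phenylvinyloxy)phenyl]methanol
Conditions: TBAF, THF, 0 °C; water work-up
Reagents that add atoms: none
Why: Fluoride cleavage of the silyl ether runs under basic conditions, which the acid-sensitive enol ether and the tertiary allyl ether survive and under which the freed alcohol cannot close onto the enol ether as a cyclic ketal.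

Step 10
Reactants: 14 [4-(2-methylbut-3-en-2-yloxy)-3-(3-methylbut-2-en-1-yl)-2-(1-phenylvinyloxy)phenyl]methanol
Product: 15 4-(2-methylbut-3-en-2-yloxy)-3-(3-methylbut-2-en-1-yl)-2-(1-phenylvinyloxy)benzaldehyde
Conditions: activated MnO2, CH2Cl2, rt
Reagents that add atoms: none
Why: Heterogeneous MnO2 oxidation of an electron-rich benzylic alcohol stops at the aldehyde and is neutral, so the enol ether and both allyl groups should be left intact.

Step 11
Reactants: 15 4-(2-methylbut-3-en-2-yloxy)-3-(3-methylbut-2-en-1-yl)-2-(1-phenylvinyloxy)benzaldehyde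
Product: 16 Griffinone C, (2S)-7-(2-methylbut-3-en-2-yloxy)-8-(3-methylbut-2-en-1-yl)-2-phenylchroman-4-one
Conditions: [Rh(cod)Cl]2 (2.5 mol%), DTBM-SEGPHOS (5.5 mol%, the enantiomer that gives 2S), NaBArF4 (5 mol%), degassed acid-free 1,2-dichloroethane, 40 °C
Reagents that add atoms: none
Why: Proposed new method: the cationic Rh(I) bisphosphine complex adds oxidatively to the formyl C–H bond, the acyl(hydrido)rhodium(III) held next to the enol ether by the ortho oxygen passes its hydride to the oxygen- and phenyl-bearing alkene carbon (the future C2) while Rh binds the terminal CH2, and C–C reductive elimination from the seven-membered acyl–alkyl rhodacycle makes the C3–C4 bond. The closest known reaction type is the Rh/chiral bisphosphine hydroacylation of 2-(2-arylallyl)benzaldehydes to 3-aryl-tetralones and of 2-(1-arylvinyl)benzaldehydes to 3-aryl-indanones; here the benzylic CH2 of the former is replaced by an ether oxygen, so the alkene is an enol ether, which has not been shown. The pyranone ring closes in a formal 6-endo-trig mode. The C2 stereocentre is set in the hydride transfer, where the C2-symmetric bisphosphine on rhodium selects the enantioface of the 1,1-disubstituted alkene, and it should persist because the medium contains neither base nor acid. The step needs endo over exo closure and hydroacylation over decarbonylation: the 1,1-disubstitution secures the first, since the exo path would need a tertiary α-oxy benzyl rhodium and reductive elimination to a quaternary carbon, and the short oxygen-bearing tether should make alkene insertion faster than CO extrusion. The prenyl group (meta to the acyl arm) and the vinyl group of the tertiary allyl ether (para) cannot reach the acyl rhodium within the molecule.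

**Compound list**

1 | 2-methylbut-3-en-2-ol | C=CC(C)(C)O | starting material
2 | lithium 2-methylbut-3-en-2-olate | [Li+].[O-]C(C)(C)C=C | intermediate
3 | tert-butyl 2-methylbut-3-en-2-yl carbonate | C=CC(C)(C)OC(=O)OC(C)(C)C | intermediate
4 | 2,4-dihydroxybenzaldehyde | O=Cc1ccc(O)cc1O | starting material
5 | 2-hydroxy-4-(2-methylbut-3-en-2-yloxy)benzaldehyde | C=CC(C)(C)Oc1ccc(C=O)c(O)c1 | intermediate
6 | Claisen dienone, 2-hydroxy-3-(3-methylbut-2-en-1-yl)-4-oxocyclohexa-1,5-diene-1-carbaldehyde (racemic, transient) | O=CC1=C(O)C(CC=C(C)C)C(=O)C=C1 | intermediate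
7 | 2,4-dihydroxy-3-(3-methylbut-2-en-1-yl)benzaldehyde | CC(C)=CCc1c(O)ccc(C=O)c1O | intermediate
8 | 2-hydroxy-4-(2-methylbut-3-en-2-yloxy)-3-(3-methylbut-2-en-1-yl)benzaldehyde | C=CC(C)(C)Oc1ccc(C=O)c(O)c1CC=C(C)C | intermediate
9 | 6-(hydroxymethyl)-3-(2-methylbut-3-en-2-yloxy)-2-(3-methylbut-2-en-1-yl)phenol | C=CC(C)(C)Oc1ccc(CO)c(O)c1CC=C(C)C | intermediate
10 | 6-[(tert-butyldimethylsilyloxy)methyl]-3-(2-methylbut-3-en-2-yloxy)-2-(3-methylbut-2-en-1-yl)phenol | C=CC(C)(C)Oc1ccc(CO[Si](C)(C)C(C)(C)C)c(O)c1CC=C(C)C | intermediate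
11 | benzoyl chloride | O=C(Cl)c1ccccc1 | starting material
12 | 6-[(tert-butyldimethylsilyloxy)methyl]-3-(2-methylbut-3-en-2-yloxy)-2-(3-methylbut-2-en-1-yl)phenyl benzoate | C=CC(C)(C)Oc1ccc(CO[Si](C)(C)C(C)(C)C)c(OC(=O)c2ccccc2)c1CC=C(C)C | intermediate
13 | tert-butyldimethyl{[4-(2-methylbut-3-en-2-yloxy)-3-(3-methylbut-2-en-1-yl)-2-(1-phenylvinyloxy)benzyl]oxy}silane | C=CC(C)(C)Oc1ccc(CO[Si](C)(C)C(C)(C)C)c(OC(=C)c2ccccc2)c1CC=C(C)C | intermediate
14 | [4-(2-methylbut-3-en-2-yloxy)-3-(3-methylbut-2-en-1-yl)-2-(1-phenylvinyloxy)phenyl]methanol | C=CC(C)(C)Oc1ccc(CO)c(OC(=C)c2ccccc2)c1CC=C(C)C | intermediate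
15 | 4-(2-methylbut-3-en-2-yloxy)-3-(3-methylbut-2-en-1-yl)-2-(1-phenylvinyloxy)benzaldehyde | C=CC(C)(C)Oc1ccc(C=O)c(OC(=C)c2ccccc2)c1CC=C(C)C | intermediate
16 | Griffinone C, (2S)-7-(2-methylbut-3-en-2-yloxy)-8-(3-methylbut-2-en-1-yl)-2-phenylchroman-4-one | C=CC(C)(C)Oc1ccc2c(c1CC=C(C)C)O[C@H](c1ccccc1)CC2=O | target

**Step count**

Total: 11 steps. Longest linear sequence: 11 steps (1 to 16 through carbonate 3); 10 steps counted from 2,4-dihydroxybenzaldehyde 4.

**Steps most likely to fail**

Step 11 (the proposed new method). The acyl rhodium hydride may lose CO and poison the catalyst. The cationic metal may act as a Lewis acid and close the enol ether onto the formyl group in an aldol-type reaction. Closure may go exo, enantioface discrimination may be weak, or the tertiary allyl ether may shift if heating is needed. The fallback uses known chemistry, sets out from 8 and returns at 16. Ethynylmagnesium bromide (3 equiv, THF, 0 °C) adds to the aldehyde to give 1-[2-hydroxy-4-(2-methylbut-3-en-2-yloxy)-3-(3-methylbut-2-en-1-yl)phenyl]prop-2-yn-1-ol F1. MnO2 (CH2Cl2, rt) oxidises it to 1-[2-hydroxy-4-(2-methylbut-3-en-2-yloxy)-3-(3-methylbut-2-en-1-yl)phenyl]prop-2-yn-1-one F2. Catalytic Et2NH in EtOH closes this by 6-endo oxa-Michael addition to 7-(2-methylbut-3-en-2-yloxy)-8-(3-methylbut-2-en-1-yl)-4H-chromen-4-one F3. Rhodium-catalysed asymmetric 1,4-addition of phenylboronic acid (Hayashi–Miyaura type; [RhCl(C2H4)2]2, chiral diene ligand of the antipode that gives 2S, substoichiometric aqueous KOH, dioxane–water, 30 °C) then forms the C2–phenyl bond and the stereocentre and should give 16; the base is kept low to avoid retro-oxa-Michael racemisation.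

Step 8. Methylenation of the hindered aryl ester may stall, the tertiary allyl aryl ether may undergo a [3,3] shift during prolonged heating, or the enol ether may hydrolyse on work-up. The fallback sets out from 10 and returns at 13. Mitsunobu etherification of phenol 10 with 2-bromo-1-phenylethanol (PPh3, DIAD, THF, 0 °C to rt) gives racemic tert-butyl{[2-(2-bromo-1-phenylethoxy)-4-(2-methylbut-3-en-2-yloxy)-3-(3-methylbut-2-en-1-yl)benzyl]oxy}dimethylsilane F4. KOtBu (THF, 0 °C) then removes HBr by E2 at the benzylic, oxygen-bearing C–H and should give 13 without heating.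

Step 3. The [3,3] shift may go partly to C5 instead of C3, the tertiary allyl group may be lost as isoprene, or a phenol may close onto the new prenyl group at high temperature. The fallback sets out from 4 and returns at 7. MOMCl/iPr2NEt (CH2Cl2) gives 2,4-bis(methoxymethoxy)benzaldehyde F5. HC(OMe)3 with catalytic PPTS in MeOH gives its dimethyl acetal, 1-(dimethoxymethyl)-2,4-bis(methoxymethoxy)benzene F6. n-BuLi (THF, 0 °C) lithiates the carbon between the two MOM ethers by directed ortho-metalation to give [3-(dimethoxymethyl)-2,6-bis(methoxymethoxy)phenyl]lithium F7. Prenyl bromide with catalytic CuI alkylates this to 1-(dimethoxymethyl)-2,4-bis(methoxymethoxy)-3-(3-methylbut-2-en-1-yl)benzene F8. Dilute HCl in MeOH at rt removes the acetal and both MOM groups and should give 7 with the prenyl group fixed at C3.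

**Further compounds**

F1 | step 11 | 1-[2-hydroxy-4-(2-methylbut-3-en-2-yloxy)-3-(3-methylbut-2-en-1-yl)phenyl]prop-2-yn-1-ol (racemic) | C#CC(O)c1ccc(OC(C)(C)C=C)c(CC=C(C)C)c1O
F2 | step 11 | 1-[2-hydroxy-4-(2-methylbut-3-en-2-yloxy)-3-(3-methylbut-2-en-1-yl)phenyl]prop-2-yn-1-one | C#CC(=O)c1ccc(OC(C)(C)C=C)c(CC=C(C)C)c1O
F3 | step 11 | 7-(2-methylbut-3-en-2-yloxy)-8-(3-methylbut-2-en-1-yl)-4H-chromen-4-one | C=CC(C)(C)Oc1ccc2c(c1CC=C(C)C)occc2=O
F4 | step 8 | tert-butyl{[2-(2-bromo-1-phenylethoxy)-4-(2-methylbut-3-en-2-yloxy)-3-(3-methylbut-2-en-1-yl)benzyl]oxy}dimethylsilane (racemic) | C=CC(C)(C)Oc1ccc(CO[Si](C)(C)C(C)(C)C)c(OC(CBr)c2ccccc2)c1CC=C(C)C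
F5 | step 3 | 2,4-bis(methoxymethoxy)benzaldehyde | COCOc1ccc(C=O)c(OCOC)c1
F6 | step 3 | 1-(dimethoxymethyl)-2,4-bis(methoxymethoxy)benzene | COCOc1ccc(C(OC)OC)c(OCOC)c1
F7 | step 3 | [3-(dimethoxymethyl)-2,6-bis(methoxymethoxy)phenyl]lithium | [Li]c1c(OCOC)ccc(C(OC)OC)c1OCOC
F8 | step 3 | 1-(dimethoxymethyl)-2,4-bis(methoxymethoxy)-3-(3-methylbut-2-en-1-yl)benzene | COCOc1ccc(C(OC)OC)c(OCOC)c1CC=C(C)C
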